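Everything rests on cutting the C4–C5 bond of ring A. C4 is a gem-dimethyl quaternary carbon and C5 lies next to oxygenated C6, so the C5 terminus of a C6 silyl dienol ether can trap a tertiary C4 cation. One Lewis-acid operation thus closes ring A, creates the quaternary C4 and the C5 ring-fusion stereocentre, and delivers a bicyclic ene-dione carrying the complete ring B oxygen and methyl pattern. The precursor is a monocyclic (S)-4-silyloxycyclohexa-2,4-dienone whose quaternary C10 holds a methyl group and a 4-chloro-4-methylpentyl arm; C10 comes from a palladium-catalysed asymmetric allylation, and the C11–C16 chain is later added at C9 from (R)-linalool.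

Key step: step 7

Numbering: labdane numbering is used for positions (C1–C10 decalin carbons, C11–C16 side chain); β is the face of the C10 methyl group.
Assumption: the trans-fused ene-dione 14 is taken to be the C5 epimer favoured at equilibrium, as is usual for 6-oxo-4,4,10-trimethyl-trans-decalins; the first fallback covers the opposite case.

Step 1
Reactants: 1 4-methoxy-2,6-dimethylphenol
Product: 2 4,4-dimethoxy-2,6-dimethylcyclohexa-2,5-dien-1-one
Conditions: PhI(OAc)2 (1.1 equiv), MeOH, 0 °C
Reagents that add atoms: methanol, CO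
Why: Oxidative dearomatisation of a para-alkoxyphenol by a hypervalent iodine oxidant, the cationic intermediate being captured by methanol at the methoxy-bearing carbon to give the symmetrical quinone monoketal.

Step 2
Reactants: 2 4,4-dimethoxy-2,6-dimethylcyclohexa-2,5-dien-1-one; 3 allyl chloroformate
Product: 5 allyl (4,4-dimethoxy-2,6-dimethylcyclohexa-1,5-dien-1-yl) carbonate, via lithium dienolate 4 (not isolated)
Conditions: LiBH(s-Bu)3 (1.05 equiv), THF, −78 °C; then allyl chloroformate, −78 → 0 °C
Reagents that add atoms: allyl chloroformate (3), C=CCOC(=O)Cl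
Why: Conjugate hydride reduction of one arm of the cross-conjugated dienone (1,2-attack is screened by the two flanking methyl groups) followed by O-acylation of the tetrasubstituted lithium enolate by the chloroformate; no stereocentre is created and any C-acylated isomer would converge in step 3.

Step 3
Reactants: 5 allyl (4,4-dimethoxy-2,6-dimethylcyclohexa-1,5-dien-1-yl) carbonate
Product: 6 (S)-6-allyl-4,4-dimethoxy-2,6-dimethylcyclohex-2-en-1-one
Conditions: Pd2(dba)3 (2.5 mol%), (R)-t-Bu-PHOX (6.25 mol%), THF, 25 °C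
Reagents that add atoms: none
Why: Decarboxylative asymmetric allylic alkylation (enantioselective Tsuji allylation): oxidative addition of zerovalent palladium and loss of CO2 give a PHOX-bound allylpalladium enolate that forms the C10 quaternary centre by inner-sphere C–C coupling, the (R)-ligand being chosen because the (S)-ligand gives (S)-2-allyl-2-methylcyclohexanone and the same facial sense corresponds here, after the change in CIP priorities caused by the ketal carbon, to the unwanted (R)-ketone.

Step 4
Reactants: 6 (S)-6-allyl-4,4-dimethoxy-2,6-dimethylcyclohex-2-en-1-one; 7 2-bromopropene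
Product: 10 (S)-2,6-dimethyl-6-(4-methylpent-4-en-1-yl)cyclohex-2-ene-1,4-dione, via B-alkyl-9-BBN adduct 8 (not isolated), via dimethyl ketal alkene 9 (not isolated)
Conditions: 9-BBN (1.1 equiv), THF, 0 °C → rt; then 2-bromopropene, Pd(dppf)Cl2 (5 mol%), Cs2CO3, DMF/H2O, rt; then 1 M aq. HCl, THF, rt
Reagents that add atoms: 2-bromopropene (7), CC(Br)=C; water, O
Why: Chemoselective anti-Markovnikov hydroboration of the monosubstituted alkene by the bulky borane (the carbonyl flanked by a quaternary carbon and the trisubstituted enone react far more slowly), B-alkyl Suzuki–Miyaura coupling with the vinyl bromide, and acid hydrolysis of the dimethyl ketal in the work-up once its role of masking the C6 carbonyl from the borane is over; C10 is untouched.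

Step 5
Reactants: 10 (S)-2,6-dimethyl-6-(4-methylpent-4-en-1-yl)cyclohex-2-ene-1,4-dione
Product: 11 (S)-6-(4-chloro-4-methylpentyl)-2,6-dimethylcyclohex-2-ene-1,4-dione
Conditions: HCl (gas, to saturation), CH2Cl2, 0 °C; cold aq. NaHCO3 wash
Reagents that add atoms: hydrogen chloride, Cl
Why: Markovnikov hydrochlorination of the 1,1-disubstituted alkene through the tertiary cation; reversible HCl addition to the ene-dione is undone by the bicarbonate wash and by the amine of step 6.

Step 6
Reactants: 11 (S)-6-(4-chloro-4-methylpentyl)-2,6-dimethylcyclohex-2-ene-1,4-dione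
Product: 12 (S)-6-(4-chloro-4-methylpentyl)-2,6-dimethyl-4-(trimethylsilyloxy)cyclohexa-2,4-dien-1-one
Conditions: Me3SiOTf (1.2 equiv), Et3N (2 equiv), CH2Cl2, −78 → 0 °C; pentane, filtration, concentration
Reagents that add atoms: trimethylsilyl trifluoromethanesulfonate, C[Si](C)(C)OS(=O)(=O)C(F)(F)F
Why: Soft enolisation with a silyl triflate and an amine: the C6 ketone can enolise only toward C5H2 (C10 is quaternary and the C9 ketone has no α-hydrogen), giving the C5=C6 silyl dienol ether, which is used crude after the non-aqueous work-up.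

Step 7
Reactants: 12 (S)-6-(4-chloro-4-methylpentyl)-2,6-dimethyl-4-(trimethylsilyloxy)cyclohexa-2,4-dien-1-one
Product: 14 (4aS,8aS)-2,5,5,8a-tetramethyl-4a,5,6,7,8,8a-hexahydronaphthalene-1,4-dione (trans-fused), via cis-fused (4aR,8aS)-ene-dione 13 (not isolated)
Conditions: TiCl4 (1.1 equiv), 2,6-di-tert-butyl-4-methylpyridine (0.3 equiv), CH2Cl2, −78 → −40 °C; aq. NaHCO3; crude in CH2Cl2, DBU (0.2 equiv), 0 °C → rt, under argon
Reagents that add atoms: none
Why: TiCl4 abstracts chloride from the tertiary C4–Cl to give the C4 carbocation, which is attacked by C5, the nucleophilic terminus of the C6 silyl dienol ether, and loss of the silyl group as Me3SiCl regenerates the C6 ketone; the closest known reaction is the Lewis-acid-mediated SN1-type α-tert-alkylation of silyl enol ethers by tertiary chlorides, used here intramolecularly. Ring A closes in a six-membered (enol-exo)-exo mode, the C5=C6 enol double bond and the departing chloride both lying outside the forming ring. Because the three-carbon tether reaches only the C5 π-lobe on the face of C1 while ring B is nearly planar, the closure should give the cis-fused ketone 13 first; C5 is α to the C6 carbonyl, so base-mediated enolisation corrects it, reprotonation taking place on the α face, anti to the axial C10 and C4β methyl groups, to give trans-fused 14 with the absolute sense fixed by C10. The step needs C-alkylation at C5 instead of proton loss from the cation or desilylation: C5 is the only nucleophilic carbon within reach (C7 is electron-poor and C10 is quaternary), the hindered pyridine scavenges adventitious HCl, and any alkene formed by E1 loss is re-ionised under the conditions.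

Step 8
Reactants: 14 (4aS,8aS)-2,5,5,8a-tetramethyl-4a,5,6,7,8,8a-hexahydronaphthalene-1,4-dione
Product: 15 (4R,4aS,8aS)-4-hydroxy-2,5,5,8a-tetramethyl-4a,5,6,7,8,8a-hexahydronaphthalen-1(4H)-one (6β-hydroxy-7-en-9-one)
Conditions: NaBH4 (0.5 equiv), CeCl3·7H2O (1.1 equiv), MeOH, −78 °C
Reagents that add atoms: none
Why: Luche 1,2-reduction: the C6 carbonyl is the less shielded one (the C9 carbonyl lies between quaternary C10 and methyl-bearing C8, as in 2,6,6-trimethylcyclohex-2-ene-1,4-dione, which reacts at the corresponding carbonyl), and hydride approaches C6 from the α face, away from the axial C10 and C4β methyl groups, to set the axial 6β-alcohol.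

Step 9
Reactants: 16 (R)-linalool
Product: 17 (R)-[(3,7-dimethylocta-1,6-dien-3-yl)oxy]triethylsilane
Conditions: Et3SiOTf (1.2 equiv), 2,6-lutidine, CH2Cl2, −78 → 0 °C
Reagents that add atoms: triethylsilyl trifluoromethanesulfonate, CC[Si](CC)(CC)OS(=O)(=O)C(F)(F)F
Why: Silylation of the tertiary allylic alcohol with a silyl triflate and a hindered pyridine base; the stereocentre (later C13) is not touched.

Step 10
Reactants: 17 (R)-[(3,7-dimethylocta-1,6-dien-3-yl)oxy]triethylsilane
Product: 18 (R)-4-methyl-4-(triethylsilyloxy)hex-5-enal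
Conditions: O3, CH2Cl2, −78 °C (indicator dye end-point); then PPh3, −78 °C → rt
Reagents that add atoms: ozone, [O-][O+]=O
Why: Chemoselective ozonolysis: the electron-rich trisubstituted alkene is cleaved much faster than the vinyl group on the silyloxy-bearing quaternary carbon, and the ozonide is reduced by the phosphine to the aldehyde.

Step 11
Reactants: 18 (R)-4-methyl-4-(triethylsilyloxy)hex-5-enal
Product: 19 (R)-3-methyl-3,6-bis(triethylsilyloxy)hexa-1,5-diene (E/Z mixture at the enol ether)
Conditions: Et3SiOTf (1.2 equiv), Et3N, CH2Cl2, 0 °C → rt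
Reagents that add atoms: triethylsilyl trifluoromethanesulfonate, CC[Si](CC)(CC)OS(=O)(=O)C(F)(F)F
Why: Soft enolisation of the aldehyde to its silyl enol ether, which marks the aldehyde carbon for excision; the E/Z mixture is of no consequence.

Step 12
Reactants: 19 (R)-3-methyl-3,6-bis(triethylsilyloxy)hexa-1,5-diene
Product: 21 (R)-3-methyl-3-(triethylsilyloxy)pent-4-en-1-ol, via nor-aldehyde 20 (not isolated)
Conditions: O3, CH2Cl2/MeOH, −78 °C (indicator dye end-point); then NaBH4, −78 → 0 °C
Reagents that add atoms: ozone, [O-][O+]=O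
Why: Ozonolysis of the enol ether, again far more reactive than the vinyl group, removes one carbon as formate, and borohydride reduction in the same flask converts the β-silyloxy aldehyde to the primary alcohol before it can eliminate.

Step 13
Reactants: 21 (R)-3-methyl-3-(triethylsilyloxy)pent-4-en-1-ol
Product: 22 (R)-5-bromo-3-methyl-3-(triethylsilyloxy)pent-1-ene
Conditions: CBr4, PPh3, 2,6-lutidine, CH2Cl2, 0 °C
Reagents that add atoms: carbon tetrabromide, BrC(Br)(Br)Br
Why: Appel reaction (SN2 displacement of the alkoxyphosphonium by bromide) on the primary alcohol, with a hindered pyridine present to keep the silyl ether from acid.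

Step 14
Reactants: 15 (4R,4aS,8aS)-4-hydroxy-2,5,5,8a-tetramethyl-4a,5,6,7,8,8a-hexahydronaphthalen-1(4H)-one; 22 (R)-5-bromo-3-methyl-3-(triethylsilyloxy)pent-1-ene
Product: 25 (1S,4R,4aS,8aS)-2,5,5,8a-tetramethyl-1-[(3R)-3-methyl-3-(triethylsilyloxy)pent-4-en-1-yl]-1,4,4a,5,6,7,8,8a-octahydronaphthalene-1,4-diol, via Grignard reagent 23 (not isolated), via organocerium reagent 24 (not isolated)
Conditions: 22 (3 equiv), Mg turnings, THF, rt → 40 °C; anhydrous CeCl3, THF, −78 °C; then 15, −78 → −40 °C; sat. aq. NH4Cl
Reagents that add atoms: none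
Why: Grignard formation and transmetalation give an organocerium reagent that adds 1,2 to the hindered C9 enone carbonyl without conjugate addition (the first equivalent is consumed as base by the C6 hydroxyl); attack is expected anti to the C10 methyl group but the C9 configuration is erased in step 16, and any minor C10 enantiomer carried from step 3 becomes a separable diastereomer here.

Step 15
Reactants: 25 (1S,4R,4aS,8aS)-2,5,5,8a-tetramethyl-1-[(3R)-3-methyl-3-(triethylsilyloxy)pent-4-en-1-yl]-1,4,4a,5,6,7,8,8a-octahydronaphthalene-1,4-diol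
Product: 26 (1R,4S,4aS,8aS)-4-hydroxy-3,4a,8,8-tetramethyl-4-[(3R)-3-methyl-3-(triethylsilyloxy)pent-4-en-1-yl]-1,4,4a,5,6,7,8,8a-octahydronaphthalen-1-yl acetate (6β-acetate)
Conditions: Ac2O, Et3N, DMAP (0.2 equiv), CH2Cl2, rt
Reagents that add atoms: acetic anhydride, CC(=O)OC(C)=O
Why: Nucleophile-catalysed (DMAP) acylation: only the secondary C6 hydroxyl reacts, the C9 hydroxyl being tertiary and wedged between quaternary C10 and C8, and the C13 oxygen being silylated.

Step 16
Reactants: 26 (1R,4S,4aS,8aS)-4-hydroxy-3,4a,8,8-tetramethyl-4-[(3R)-3-methyl-3-(triethylsilyloxy)pent-4-en-1-yl]-1,4,4a,5,6,7,8,8a-octahydronaphthalen-1-yl acetate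
Product: 27 (1S,4aS,8aS)-3,4a,8,8-tetramethyl-4-[(3R)-3-methyl-3-(triethylsilyloxy)pent-4-en-1-yl]-2-oxo-1,2,4a,5,6,7,8,8a-octahydronaphthalen-1-yl acetate
Conditions: pyridinium chlorochromate C5H5NH[CrO3Cl] (3 equiv), powdered 4 Å molecular sieves, CH2Cl2, rt
Reagents that add atoms: pyridinium chlorochromate C5H5NH[CrO3Cl], [O-][Cr](=O)(=O)Cl.c1cc[nH+]cc1
Why: Babler–Dauben oxidative 1,3-transposition: the tertiary allylic alcohol forms a chromate ester that undergoes a [3,3]-sigmatropic shift to C7 and is then oxidised by hexavalent chromium to the C7 ketone with the C8=C9 double bond, erasing the C9 stereocentre and leaving C5, C6, C10 and C13 untouched.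

Step 17
Reactants: 27 (1S,4aS,8aS)-3,4a,8,8-tetramethyl-4-[(3R)-3-methyl-3-(triethylsilyloxy)pent-4-en-1-yl]-2-oxo-1,2,4a,5,6,7,8,8a-octahydronaphthalen-1-yl acetate
Product: 28 (1S,4aS,8aS)-4-[(3R)-3-hydroxy-3-methylpent-4-en-1-yl]-3,4a,8,8-tetramethyl-2-oxo-1,2,4a,5,6,7,8,8a-octahydronaphthalen-1-yl acetate (CNP0328351.1)
Conditions: HF·pyridine, pyridine, THF, 0 °C → rt
Reagents that add atoms: none
Why: Fluoride-induced cleavage of the tertiary triethylsilyl ether under pyridine-buffered conditions, which avoids base that could epimerise C6 (now α to the C7 ketone) or cleave the acetate and avoids acid strong enough to ionise the tertiary allylic alcohol.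

Compound list
1 | 4-methoxy-2,6-dimethylphenol | COc1cc(C)c(O)c(C)c1 | starting material
2 | 4,4-dimethoxy-2,6-dimethylcyclohexa-2,5-dien-1-one | COC1(OC)C=C(C)C(=O)C(C)=C1 | intermediate
3 | allyl chloroformate | C=CCOC(=O)Cl | starting material
4 | lithium 4,4-dimethoxy-2,6-dimethylcyclohexa-1,5-dien-1-olate (not isolated) | [Li+].[O-]C1=C(C)CC(OC)(OC)C=C1C | intermediate
5 | allyl (4,4-dimethoxy-2,6-dimethylcyclohexa-1,5-dien-1-yl) carbonate | C=CCOC(=O)OC1=C(C)CC(OC)(OC)C=C1C | intermediate
6 | (S)-6-allyl-4,4-dimethoxy-2,6-dimethylcyclohex-2-en-1-one | O=C1C(C)=CC(OC)(OC)C[C@]1(C)CC=C | intermediate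
7 | 2-bromopropene | CC(Br)=C | starting material
8 | (S)-6-[3-(9-borabicyclo[3.3.1]nonan-9-yl)propyl]-4,4-dimethoxy-2,6-dimethylcyclohex-2-en-1-one (not isolated) | O=C1C(C)=CC(OC)(OC)C[C@]1(C)CCCB1C2CCCC1CCC2 | intermediate
9 | (S)-4,4-dimethoxy-2,6-dimethyl-6-(4-methylpent-4-en-1-yl)cyclohex-2-en-1-one (not isolated) | O=C1C(C)=CC(OC)(OC)C[C@]1(C)CCCC(C)=C | intermediate
10 | (S)-2,6-dimethyl-6-(4-methylpent-4-en-1-yl)cyclohex-2-ene-1,4-dione | O=C1C(C)=CC(=O)C[C@]1(C)CCCC(C)=C | intermediate
11 | (S)-6-(4-chloro-4-methylpentyl)-2,6-dimethylcyclohex-2-ene-1,4-dione | O=C1C(C)=CC(=O)C[C@]1(C)CCCC(C)(C)Cl | intermediate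
12 | (S)-6-(4-chloro-4-methylpentyl)-2,6-dimethyl-4-(trimethylsilyloxy)cyclohexa-2,4-dien-1-one | O=C1C(C)=CC(O[Si](C)(C)C)=C[C@]1(C)CCCC(C)(C)Cl | intermediate
13 | (4aR,8aS)-2,5,5,8a-tetramethyl-4a,5,6,7,8,8a-hexahydronaphthalene-1,4-dione, cis-fused (not isolated) | O=C1C(C)=CC(=O)[C@@H]2C(C)(C)CCC[C@]12C | intermediate
14 | (4aS,8aS)-2,5,5,8a-tetramethyl-4a,5,6,7,8,8a-hexahydronaphthalene-1,4-dione, trans-fused | O=C1C(C)=CC(=O)[C@H]2C(C)(C)CCC[C@]12C | intermediate
15 | (4R,4aS,8aS)-4-hydroxy-2,5,5,8a-tetramethyl-4a,5,6,7,8,8a-hexahydronaphthalen-1(4H)-one | O=C1C(C)=C[C@@H](O)[C@H]2C(C)(C)CCC[C@]12C | intermediate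
16 | (R)-linalool | C=C[C@](C)(O)CCC=C(C)C | starting material
17 | (R)-[(3,7-dimethylocta-1,6-dien-3-yl)oxy]triethylsilane | C=C[C@](C)(O[Si](CC)(CC)CC)CCC=C(C)C | intermediate
18 | (R)-4-methyl-4-(triethylsilyloxy)hex-5-enal | C=C[C@](C)(O[Si](CC)(CC)CC)CCC=O | intermediate
19 | (R)-3-methyl-3,6-bis(triethylsilyloxy)hexa-1,5-diene (E/Z mixture at C5=C6, both isomers used) | C=C[C@](C)(O[Si](CC)(CC)CC)CC=CO[Si](CC)(CC)CC | intermediate
20 | (R)-3-methyl-3-(triethylsilyloxy)pent-4-enal (not isolated) | C=C[C@](C)(O[Si](CC)(CC)CC)CC=O | intermediate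
21 | (R)-3-methyl-3-(triethylsilyloxy)pent-4-en-1-ol | C=C[C@](C)(O[Si](CC)(CC)CC)CCO | intermediate
22 | (R)-5-bromo-3-methyl-3-(triethylsilyloxy)pent-1-ene | C=C[C@](C)(O[Si](CC)(CC)CC)CCBr | intermediate
23 | [(R)-3-methyl-3-(triethylsilyloxy)pent-4-en-1-yl]magnesium bromide (not isolated) | C=C[C@](C)(O[Si](CC)(CC)CC)CC[Mg]Br | intermediate
24 | dichloro[(R)-3-methyl-3-(triethylsilyloxy)pent-4-en-1-yl]cerium (not isolated) | C=C[C@](C)(O[Si](CC)(CC)CC)CC[Ce](Cl)Cl | intermediate
25 | (1S,4R,4aS,8aS)-2,5,5,8a-tetramethyl-1-[(3R)-3-methyl-3-(triethylsilyloxy)pent-4-en-1-yl]-1,4,4a,5,6,7,8,8a-octahydronaphthalene-1,4-diol (6β,9β-diol; the C9 epimer is equally serviceable) | C=C[C@](C)(O[Si](CC)(CC)CC)CC[C@]1(O)C(C)=C[C@@H](O)[C@H]2C(C)(C)CCC[C@]12C | intermediate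
26 | (1R,4S,4aS,8aS)-4-hydroxy-3,4a,8,8-tetramethyl-4-[(3R)-3-methyl-3-(triethylsilyloxy)pent-4-en-1-yl]-1,4,4a,5,6,7,8,8a-octahydronaphthalen-1-yl acetate | C=C[C@](C)(O[Si](CC)(CC)CC)CC[C@]1(O)C(C)=C[C@@H](OC(C)=O)[C@H]2C(C)(C)CCC[C@]12C | intermediate
27 | (1S,4aS,8aS)-3,4a,8,8-tetramethyl-4-[(3R)-3-methyl-3-(triethylsilyloxy)pent-4-en-1-yl]-2-oxo-1,2,4a,5,6,7,8,8a-octahydronaphthalen-1-yl acetate | C=C[C@](C)(O[Si](CC)(CC)CC)CCC1=C(C)C(=O)[C@@H](OC(C)=O)[C@H]2C(C)(C)CCC[C@]12C | intermediate
28 | (1S,4aS,8aS)-4-[(3R)-3-hydroxy-3-methylpent-4-en-1-yl]-3,4a,8,8-tetramethyl-2-oxo-1,2,4a,5,6,7,8,8a-octahydronaphthalen-1-yl acetate, i.e. (13R)-6β-acetoxy-13-hydroxylabda-8,14-dien-7-one | C=C[C@](C)(O)CCC1=C(C)C(=O)[C@@H](OC(C)=O)[C@H]2C(C)(C)CCC[C@]12C | target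

Total step count: 17 (12 on the decalin line, 5 for the side-chain bromide).
Longest linear sequence: 12 steps (steps 1–8 and 14–17, from 4-methoxy-2,6-dimethylphenol).

Steps most likely to fail

1. Step 7 (key step). The ring closure can only deliver the cis-fused ketone, so the outcome depends on base-mediated epimerisation at C5, which may stop at a mixture still rich in the cis isomer. Proton loss from the C4 cation is the lesser concern, because the alkene is re-ionised and desilylated material returns to 11. The fallback replaces thermodynamic by kinetic control. It sets out from 13, isolated after the TiCl4 stage with the DBU treatment left out. 13 is deprotonated at C5 with KN(SiMe3)2 in THF at −78 °C to potassium (8aS)-2,5,5,8a-tetramethyl-1-oxo-1,5,6,7,8,8a-hexahydronaphthalen-4-olate F1. The cold dienolate solution is then added to acetic acid in THF at −78 °C. Kinetic protonation should take place on the α face, opposite the two axial methyl groups that flank C5, and the route is rejoined at 14, which is reduced at once in step 8.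

2. Step 2. Hydride may be delivered 1,2 to the carbonyl, or the dienolate may lose methoxide and rearomatise before it is acylated. The fallback sets out from 2 and replaces the borohydride by a transition-metal 1,4-hydrosilylation. RhCl(PPh3)3 (1 mol%) and Et3SiH in toluene at 50 °C should give triethyl[(4,4-dimethoxy-2,6-dimethylcyclohexa-1,5-dien-1-yl)oxy]silane F2. This silyl enol ether then enters the asymmetric allylation directly (Pd2(dba)3, (R)-t-Bu-PHOX, diallyl carbonate, Bu4N[Ph3SiF2] 0.35 equiv, THF, 25 °C), and the route is rejoined at 6, bypassing 5.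

3. Step 16. The hindered tertiary allylic alcohol may ionise and dehydrate to dienes, or the tertiary silyl ether may be lost under the acidic chromium reagent, before the chromate shift occurs. The fallback sets out from 26 and separates transposition from oxidation. Ph3SiOReO3 (catalytic, Et2O, 0 °C) should move the hydroxyl from C9 to C7, towards the tetrasubstituted C8=C9 alkene, giving (1S,4aS,8aS)-2-hydroxy-3,4a,8,8-tetramethyl-4-[(3R)-3-methyl-3-(triethylsilyloxy)pent-4-en-1-yl]-1,2,4a,5,6,7,8,8a-octahydronaphthalen-1-yl acetate F3 as a mixture of C7 epimers. Both epimers are oxidised with Dess–Martin periodinane and NaHCO3 in CH2Cl2, and the route is rejoined at 27.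

Further compounds
F1 | step 7 | potassium (8aS)-2,5,5,8a-tetramethyl-1-oxo-1,5,6,7,8,8a-hexahydronaphthalen-4-olate | O=C1C(C)=CC([O-])=C2C(C)(C)CCC[C@]12C.[K+]
F2 | step 2 | triethyl[(4,4-dimethoxy-2,6-dimethylcyclohexa-1,5-dien-1-yl)oxy]silane | CC[Si](CC)(CC)OC1=C(C)CC(OC)(OC)C=C1C
F3 | step 16 | (1S,4aS,8aS)-2-hydroxy-3,4a,8,8-tetramethyl-4-[(3R)-3-methyl-3-(triethylsilyloxy)pent-4-en-1-yl]-1,2,4a,5,6,7,8,8a-octahydronaphthalen-1-yl acetate (both C7 epimers) | C=C[C@](C)(O[Si](CC)(CC)CC)CCC1=C(C)C(O)[C@@H](OC(C)=O)[C@H]2C(C)(C)CCC[C@]12C
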